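The earlier runs and the new flask are simulated with made-up constants; the scatter is artificial.

The ratio of E to G at the plateau of this flask shows how hard X competes for Q, and that ratio per unit of X is the number worth carrying.

| flask | J | X | remark | time |
|---|---|---|---|---|
| south-east | 1 mM | 1 mM | the very flask that is asked about, followed so far |  |
| flask | 1.0 mM | 1.00 mM |  | 15 min |

south-east run (percent of the J charged)

| time / min | J / % | E / % | Z / % |
|---|---|---|---|
| 1.00 | 4.1 | 40.9 | 27.6 |
| 2.50 | 0.2 | 45.4 | 28.7 |
| 5.00 | 0.8 | 45.9 | 28.4 |
| 8.00 | 0.3 | 45.3 | 28.7 |

(readings scatter by 0.3 percentage points)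

- percentages count the J that a species holds: one Z counts as two
- the earlier runs were read with a standard deviation of 0.3 percentage points
- what may be going on: 2 Q -> Z; J -> Q; X + Q -> E; Q -> G
- the reaction counts as stopped when no species that holds the J changes by six tenths of a point or more over the second half of the time

1. the state of affairs at 15 min: stopped, and by what, or still going (X has run out first / all of J has reacted / it is still moving)
2. part of the J gone at 15 min
3. the E standing at 15 min, as a percentage of the J charged
4. the Z standing at 15 min, as a percentage of the J charged

On the scheme offered, J goes to Q, and Q leaves in three ways: in pairs to Z, alone to G, and with X to E. The readings of E and Z in the flask stand flat from 2.50 min on, with means of 45.5% and 28.6%. Taking Q as gone, the remainder of 25.9% is read as G.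

On that scheme the steps to E and to G each take one Q, so Q cancels from the ratio of their rates, and E forms over G in proportion to X. The bench rule freezes X at its charge, which gives 1.76 mM⁻¹. The border of that rule is the ratio of X drawn to X charged, here 45.5%, so X is far from frozen. Freezing X instead at the mean of its start and end, 0.772 mM, gives the selectivity factor s, E over G per unit of mean X, read here as 2.28 mM⁻¹.

The forecast says all of J has reacted, with 100% gone, E 45.5% and Z 28.6%, on the grounds that “E and Z stay flat from 2.5 to 8 min”.

The flask at 15 min gives all of J has reacted, with 100% gone, E 45.7% and Z 28.5%.

    2 Q → Z (k = 92.0 M⁻¹ s⁻¹)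
    J → Q (k = 0.0540 s⁻¹)
    X + Q → E (k = 59.0 M⁻¹ s⁻¹)
    Q → G (k = 0.0250 s⁻¹)

At the charged X of the flask, Q has a half-life of 0.20 min by the step to E, shorter than the 0.46 min by the step to G, and at 15.0 min the flask holds E 45.7% against G 25.8%. A neighbour flask charged with 0.60 mM of X, its J as in the flask, keeps 48.0% of that X at 15.0 min, so its mean X is 0.444 mM, s times that mean gives E over G of 1.01, and that neighbour holds E 31.2% against G 31.1%.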